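Numbering: C1 (O-angelate), C2 (O-isovalerate), C3 (OH), C4 (CMe2), C5 (cyclobutane CH), C6 (bridgehead next to the C7 ketone), C8=C9(Me), C10 (second bridgehead), C11 (quaternary C-Me); ring A = C5-C6-C7-C8-C9-C10, ring B = C1-C2-C3-C4-C5-C10-C11, ring C = cyclobutane C5-C6-C11-C10.
Feature: the ring C bond C6-C11 ties the α-carbon of the C7 ketone to the α-carbon of oxygenated C1. With C1 as a ketone it is the central bond of a 1,4-diketone, so it is cut as the oxidative union of two enolates of a cis-fused A/B enedione.
The carbinols and esters come after the skeleton: reagent-controlled reduction at C1 with the C7 enone masked, dihydroxylation of C2=C3 anti to C1-OH, then a 2,3-acetonide that orders the acylations (C1 angelate first, C2 isovalerate second).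
The enedione comes from ring-closing metathesis (C2=C3, ring B) and allylic oxidation (C7). Its cis junction comes from an Ireland-Claisen shift that carries C11 from C8-O to C10 on the face of the C5 substituent.
Ring A is made first, by organocatalytic Michael addition and aldol condensation of 3,3-dimethylpent-4-enal with ethyl vinyl ketone (sets C5). Ring order: A, then B, then C.

Key step: step 11

Assumption: C11 forms as a mixture of epimers in the Claisen step and is drawn as one epimer up to the key-step precursor. Both epimers give the same enolate, so they are carried on together.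

Step 1
Reactants: 1 methyl 3,3-dimethylpent-4-enoate
Product: 2 3,3-dimethylpent-4-enal
Conditions: iBu2AlH (1.05 equiv), CH2Cl2, −78 °C; aq. potassium sodium tartrate
Reagents that add atoms: none
Why: Partial ester reduction with iBu2AlH stops at the aluminium hemiacetal at −78 °C, which collapses to the aldehyde only on work-up; no stereocentre is involved.

Step 2
Reactants: 2 3,3-dimethylpent-4-enal; 3 pent-1-en-3-one (ethyl vinyl ketone)
Product: 4 (2S)-2-(2-methylbut-3-en-2-yl)-5-oxoheptanal
Conditions: (S)-2-[methoxy(diphenyl)methyl]pyrrolidine (10 mol %), ethyl 3,4-dihydroxybenzoate (20 mol %), neat, 4 °C to rt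
Reagents that add atoms: none
Why: Enamine-catalysed asymmetric Michael addition of an aldehyde to a vinyl ketone, in which the E-enamine of 2 reacts on the face turned away from the diphenyl(methoxy)methyl group, so the (S)-catalyst should set C5 as (S) while the catechol cocatalyst activates the enone by hydrogen bonding.

Step 3
Reactants: 4 (2S)-2-(2-methylbut-3-en-2-yl)-5-oxoheptanal
Product: 5 (4R)-2-methyl-4-(2-methylbut-3-en-2-yl)cyclohex-2-en-1-one
Conditions: LiOH (cat.), iPrOH, rt
Reagents that add atoms: none
Why: Intramolecular aldol condensation in which only the CH2 of the ethyl ketone (future C9) reaches the aldehyde (future C10) through a six-membered ring, dehydration gives the trisubstituted enone, and the mild base should leave the hindered C5-H untouched.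

Step 4
Reactants: 5 (4R)-2-methyl-4-(2-methylbut-3-en-2-yl)cyclohex-2-en-1-one
Product: 6 (1R,4R)-2-methyl-4-(2-methylbut-3-en-2-yl)cyclohex-2-en-1-ol (trans)
Conditions: NaBH4, CeCl3·7H2O, MeOH, −40 °C
Reagents that add atoms: none
Why: Luche reduction gives 1,2-addition only, and axial hydride delivery to the half-chair with the tert-alkyl group pseudo-equatorial should place C8-OH pseudo-equatorial, trans to the C5 substituent.

Step 5
Reactants: 6 (1R,4R)-2-methyl-4-(2-methylbut-3-en-2-yl)cyclohex-2-en-1-ol; 7 propionic acid
Product: 8 (1S,4R)-2-methyl-4-(2-methylbut-3-en-2-yl)cyclohex-2-en-1-yl propanoate (cis)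
Conditions: PPh3, DIAD, toluene, 0 °C to rt
Reagents that add atoms: none
Why: Mitsunobu esterification displaces the oxyphosphonium ion by SN2 with inversion at C8, so the propionate ends up cis to the C5 substituent, and SN2' attack at C10 is blocked by the neighbouring tert-alkyl group.

Step 6
Reactants: 8 (1S,4R)-2-methyl-4-(2-methylbut-3-en-2-yl)cyclohex-2-en-1-yl propanoate
Product: 11 (2R)-2-[(1S,6R)-2-methyl-6-(2-methylbut-3-en-2-yl)cyclohex-2-en-1-yl]propanoic acid, via silyl ketene acetal 9 (not isolated), via trimethylsilyl ester 10 (not isolated)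
Conditions: LiN(iPr)2 (LDA), THF, −78 °C; Me3SiCl; −78 to 50 °C; dilute aq. HCl work-up
Reagents that add atoms: chlorotrimethylsilane, C[Si](C)(C)Cl (its silicon is held only by 9 and 10)
Why: Ireland-Claisen rearrangement, a suprafacial [3,3] shift that delivers C11 to C10 on the face that C8-O leaves (pseudo-axial C-O favoured by allylic strain with the C9 methyl group, tert-alkyl group pseudo-equatorial), which sets C10 with C11 cis to C4 and moves the alkene to C8=C9; the C11 epimer ratio is of no consequence.

Step 7
Reactants: 11 (2R)-2-[(1S,6R)-2-methyl-6-(2-methylbut-3-en-2-yl)cyclohex-2-en-1-yl]propanoic acid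
Product: 13 Weinreb amide of 11, via acyl imidazolide 12 (not isolated)
Conditions: CDI, CH2Cl2, rt; then MeNH(OMe)·HCl, rt
Reagents that add atoms: 1,1'-carbonyldiimidazole, O=C(n1ccnc1)n1ccnc1 (its imidazole is held only by 12); N,O-dimethylhydroxylamine hydrochloride, CNOC.Cl
Why: Amide formation through the acyl imidazolide is mild, leaves both alkenes alone and gives the N-methoxy-N-methylamide needed for a single carbon nucleophile addition.

Step 8
Reactants: 13 Weinreb amide of 11
Product: 14 (4R)-4-[(1S,6R)-2-methyl-6-(2-methylbut-3-en-2-yl)cyclohex-2-en-1-yl]pent-1-en-3-one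
Conditions: CH2=CHMgBr, THF, −20 to 0 °C; poured into cold 1 M aq. HCl
Reagents that add atoms: vinylmagnesium bromide, C=C[Mg]Br
Why: Weinreb ketone synthesis, in which the magnesium chelate of the tetrahedral adduct survives until the cold acidic quench, so only one vinyl group is added and the released amine is protonated before it can add to the vinyl ketone.

Step 9
Reactants: 14 (4R)-4-[(1S,6R)-2-methyl-6-(2-methylbut-3-en-2-yl)cyclohex-2-en-1-yl]pent-1-en-3-one
Product: 15 cis-fused bicyclic dienone (C1 ketone; C2=C3; C8=C9; C7 = CH2; 5-H/10-H cis)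
Conditions: second-generation Hoveyda-Grubbs catalyst RuCl2(H2IMes)(=CH-C6H4-2-OiPr) (5 mol %), toluene (2 mM), 80 °C
Reagents that add atoms: none
Why: Ring-closing metathesis, in which the cis side chains and the gem-dimethyl group hold the two terminal alkenes together, the trisubstituted C8=C9 alkene stays out, loss of ethene drives closure, and a seven-membered ring can hold only the Z-alkene.

Step 10
Reactants: 15 cis-fused bicyclic dienone
Product: 16 cis-fused bicyclo[5.4.0]undecadiene-dione (C1 enone in ring B; C7 enone in ring A; 5-H/10-H cis)
Conditions: CrO3, 3,5-dimethylpyrazole, CH2Cl2, −20 °C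
Reagents that add atoms: chromium trioxide, O=[Cr](=O)=O
Why: Allylic oxidation with the CrO3-3,5-dimethylpyrazole complex (hexavalent chromium), the standard way from a trisubstituted cycloalkene to the β,β-disubstituted enone, where C7 is the only allylic CH2, C10-H is tertiary and shielded and cannot give a ketone, and the ring B enone has no allylic hydrogen because C4 is quaternary.

Step 11
Reactants: 16 cis-fused bicyclo[5.4.0]undecadiene-dione
Product: 18 tricyclic bis-enone (C1 ketone; C2=C3; C7 enone; ring C closed), via dilithium bis-enolate 17 (not isolated)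
Conditions: 16 added slowly to LiN(iPr)2 (2.2 equiv), THF, −78 °C; then cannulated into Fe(acac)3 (2.2 equiv), THF (final 2 mM), −78 °C to rt
Reagents that add atoms: lithium diisopropylamide, [Li+].CC(C)[N-]C(C)C (its lithium is held only by 17)
Why: Adding 16 slowly to excess LiN(iPr)2 removes the kinetic α'-proton at C6 of the ring A enone and C11-H, the only enolisable proton of the ring B enone (C4 is quaternary), so that both ketones are enolates (17) before a mono-enolate can attack the other carbonyl in a transannular aldol addition. Trivalent iron takes one electron from the more electron-rich, tetrasubstituted C1=C11 enolate, the tertiary α-keto radical at C11 adds to C6 of the second enolate, and a second equivalent of Fe(acac)3 oxidises the resulting ketyl to the C7 ketone, which makes the C6-C11 bond formation irreversible. The closest known reaction type is the intramolecular oxidative coupling of ketone and ester bis-enolates with iron and copper salts, which has closed cyclobutane-1,2-dicarboxylates from adipate dienolates. Ring C closes in the 4-exo-trig mode across C6-C5-C10-C11, helped by the expected ground-state conformation of the cis-fused system, in which allylic strain with the C9 methyl group keeps C11 pseudo-axial on ring A, close above the π-lobe of C6, while C4 stays pseudo-equatorial. C6 and C11 are both set by C5 and C10, because the short tether lets the two carbons meet only on the ring A face that carries C11, which puts C1 on the side of C4 and the C11 methyl group over the C7-C9 bridge; the earlier C11 configuration plays no part. The step needs ring closure to beat dimerisation and hydrogen abstraction, which the 1,4-proximity of the two carbons, the 2 mM dilution and the inverse addition to the oxidant are meant to secure.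

Step 12
Reactants: 18 tricyclic bis-enone
Product: 19 C7 triethylsilyl dienol ether of 18 (C7(OSiEt3)=C8; exocyclic C9=CH2; C1 enone free)
Conditions: Et3SiOTf, Et3N, CH2Cl2, 0 °C
Reagents that add atoms: triethylsilyl trifluoromethanesulfonate, CC[Si](CC)(CC)OS(=O)(=O)C(F)(F)F
Why: Soft enolisation with a silyl triflate and an amine, in which the C7 enone can lose a proton only from the C9 methyl group (C6 and C10 are bridgeheads) and the C1 enone has no enolisable hydrogen at all (C11 and C4 quaternary), so only the less hindered C7 carbonyl, which would otherwise be reduced first, is masked.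

Step 13
Reactants: 19 C7 triethylsilyl dienol ether of 18
Product: 21 tricyclic C1 (R)-allylic alcohol (C7 enone restored), via catecholborate 20 (not isolated)
Conditions: (S)-2-methyl-CBS-oxazaborolidine (0.5 equiv), catecholborane, toluene, −78 to −40 °C; then MeOH, K2CO3 (cat.), 0 °C to rt
Reagents that add atoms: catecholborane, B1Oc2ccccc2O1 (its boron and catechol are held only by 20)
Why: Corey-Bakshi-Shibata reduction, needed because the two faces of the C1 ketone are related by the near mirror plane of the cage (C6 side against C10 side); with quaternary C11 as the large and C2H= as the small group the (S)-catalyst should deliver hydride from the C10 side to give the (R)-carbinol with O on the C6 side, the s-trans enone takes 1,2-addition only, and basic methanolysis then frees the alcohol and returns the conjugated C7 enone without acid, which the cyclobutylcarbinyl allylic alcohol would not tolerate.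

Step 14
Reactants: 21 tricyclic C1 (R)-allylic alcohol
Product: 22 1,2,3-triol (C1-OH trans to the cis C2/C3 diol; C7 enone intact)
Conditions: OsO4 (5 mol %), NMO, acetone/H2O, rt
Reagents that add atoms: N-methylmorpholine N-oxide, C[N+]1([O-])CCOCC1; water, O
Why: Upjohn dihydroxylation, in which the electron-poor, trisubstituted enone alkene C8=C9 stays untouched and OsO4 adds suprafacially to C2=C3 on the face opposite the allylic C1-OH (the usual anti selectivity of allylic alcohols, the two C4 methyl groups screening both faces alike), which sets C2 and C3 cis to each other and trans to C1-O.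

Step 15
Reactants: 22 1,2,3-triol
Product: 23 2,3-acetonide with free C1-OH
Conditions: Me2C(OMe)2, PPTS (cat.), CH2Cl2, rt
Reagents that add atoms: 2,2-dimethoxypropane, COC(C)(C)OC
Why: Acetalisation under thermodynamic control picks the cis-2,3-diol, because a dioxolane on the trans-1,2-diol would be strained, and so leaves only C1-OH free.

Step 16
Reactants: 23 2,3-acetonide with free C1-OH; 24 angelic acid
Product: 26 C1 angelate 2,3-acetonide, via mixed anhydride 25 (not isolated)
Conditions: 24, 2,4,6-trichlorobenzoyl chloride, Et3N, toluene, rt; then 23, 80 °C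
Reagents that add atoms: 2,4,6-trichlorobenzoyl chloride, O=C(Cl)c1c(Cl)cc(Cl)cc1Cl (its aroyl group is held only by 25)
Why: Yamaguchi-type esterification through the mixed anhydride, run without a nucleophilic catalyst, acylates hindered secondary alcohols with angelic acid while avoiding the addition-elimination path that turns the Z-angelate into the E-tiglate, and C1 keeps its configuration because its C-O bond is not touched.

Step 17
Reactants: 26 C1 angelate 2,3-acetonide
Product: 27 C1 angelate 2,3-diol
Conditions: AcOH/H2O (4:1), 40 °C
Reagents that add atoms: none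
Why: Mild aqueous acid hydrolyses the dioxolane while the ester, the enone and the rearrangement-prone cage, which would not stand strong acid, should survive.

Step 18
Reactants: 27 C1 angelate 2,3-diol; 28 isovaleryl chloride
Product: 29 CNP0251293.1 (target)
Conditions: 28 (1.1 equiv), pyridine, CH2Cl2, −20 to 0 °C
Reagents that add atoms: none
Why: Kinetically controlled monoacylation, in which the neopentylic C3-OH next to C4Me2 should react much more slowly than C2-OH, so one equivalent of acid chloride at low temperature without a nucleophilic catalyst should give the C2 ester with no stereocentre touched.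

Compound list
1 | methyl 3,3-dimethylpent-4-enoate | C=CC(C)(C)CC(=O)OC | starting material
2 | 3,3-dimethylpent-4-enal | C=CC(C)(C)CC=O | intermediate
3 | pent-1-en-3-one (ethyl vinyl ketone) | C=CC(=O)CC | starting material
4 | (2S)-2-(2-methylbut-3-en-2-yl)-5-oxoheptanal | O=C[C@@H](CCC(=O)CC)C(C)(C)C=C | intermediate
5 | (4R)-2-methyl-4-(2-methylbut-3-en-2-yl)cyclohex-2-en-1-one | O=C1CC[C@@H](C(C)(C)C=C)C=C1C | intermediate
6 | (1R,4R)-2-methyl-4-(2-methylbut-3-en-2-yl)cyclohex-2-en-1-ol (trans) | O[C@@H]1CC[C@@H](C(C)(C)C=C)C=C1C | intermediate
7 | propionic acid | CCC(=O)O | starting material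
8 | (1S,4R)-2-methyl-4-(2-methylbut-3-en-2-yl)cyclohex-2-en-1-yl propanoate (cis) | CCC(=O)O[C@H]1CC[C@@H](C(C)(C)C=C)C=C1C | intermediate
9 | (E)-trimethylsilyl ketene acetal of 8 | C/C=C(/O[Si](C)(C)C)O[C@H]1CC[C@@H](C(C)(C)C=C)C=C1C | intermediate
10 | trimethylsilyl ester of 11 | C[Si](C)(C)OC(=O)[C@H](C)[C@H]1C(C)=CCC[C@H]1C(C)(C)C=C | intermediate
11 | (2R)-2-[(1S,6R)-2-methyl-6-(2-methylbut-3-en-2-yl)cyclohex-2-en-1-yl]propanoic acid | OC(=O)[C@H](C)[C@H]1C(C)=CCC[C@H]1C(C)(C)C=C | intermediate
12 | acyl imidazolide of 11 | O=C(n1ccnc1)[C@H](C)[C@H]1C(C)=CCC[C@H]1C(C)(C)C=C | intermediate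
13 | N-methoxy-N-methylamide (Weinreb amide) of 11 | CON(C)C(=O)[C@H](C)[C@H]1C(C)=CCC[C@H]1C(C)(C)C=C | intermediate
14 | (4R)-4-[(1S,6R)-2-methyl-6-(2-methylbut-3-en-2-yl)cyclohex-2-en-1-yl]pent-1-en-3-one | C=CC(=O)[C@H](C)[C@H]1C(C)=CCC[C@H]1C(C)(C)C=C | intermediate
15 | cis-fused bicyclic dienone (C1 ketone, C2=C3, C8=C9, C7 = CH2) | O=C1C=CC(C)(C)[C@@H]2CCC=C(C)[C@@H]2[C@H]1C | intermediate
16 | cis-fused bicyclo[5.4.0]undecadiene-dione (key-step precursor) | O=C1C=CC(C)(C)[C@@H]2CC(=O)C=C(C)[C@@H]2[C@H]1C | intermediate
17 | dilithium bis-enolate of 16 (C6=C7-OLi and C11=C1-OLi) | [Li]OC1=C(C)[C@H]2C(C)=CC(O[Li])=C[C@H]2C(C)(C)C=C1 | intermediate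
18 | tricyclic bis-enone (key-step product, tricyclo[5.4.0.0(2,8)]undecane skeleton) | O=C1C=CC(C)(C)[C@@H]2[C@H]3C(=O)C=C(C)[C@@H]2[C@@]13C | intermediate
19 | C7 triethylsilyl dienol ether of 18 | O=C1C=CC(C)(C)[C@@H]2[C@H]3C(O[Si](CC)(CC)CC)=CC(=C)[C@@H]2[C@@]13C | intermediate
20 | C1 catecholborate of the reduced, still masked tricycle | B4(Oc5ccccc5O4)O[C@@H]1C=CC(C)(C)[C@@H]2[C@H]3C(O[Si](CC)(CC)CC)=CC(=C)[C@@H]2[C@@]13C | intermediate
21 | tricyclic C1 (R)-allylic alcohol with C7 enone | O[C@@H]1C=CC(C)(C)[C@@H]2[C@H]3C(=O)C=C(C)[C@@H]2[C@@]13C | intermediate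
22 | 1,2,3-triol | O[C@@H]1[C@@H](O)[C@@H](O)C(C)(C)[C@@H]2[C@H]3C(=O)C=C(C)[C@@H]2[C@@]13C | intermediate
23 | 2,3-acetonide with free C1-OH | O[C@@H]1[C@H]4OC(C)(C)O[C@H]4C(C)(C)[C@@H]2[C@H]3C(=O)C=C(C)[C@@H]2[C@@]13C | intermediate
24 | angelic acid | C/C=C(/C)C(=O)O | starting material
25 | angelic 2,4,6-trichlorobenzoic mixed anhydride | C/C=C(/C)C(=O)OC(=O)c1c(Cl)cc(Cl)cc1Cl | intermediate
26 | C1 angelate 2,3-acetonide | C/C=C(/C)C(=O)O[C@@H]1[C@H]4OC(C)(C)O[C@H]4C(C)(C)[C@@H]2[C@H]3C(=O)C=C(C)[C@@H]2[C@@]13C | intermediate
27 | C1 angelate 2,3-diol | C/C=C(/C)C(=O)O[C@@H]1[C@@H](O)[C@@H](O)C(C)(C)[C@@H]2[C@H]3C(=O)C=C(C)[C@@H]2[C@@]13C | intermediate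
28 | isovaleryl chloride | CC(C)CC(=O)Cl | starting material
29 | CNP0251293.1 | C/C=C(/C)C(=O)O[C@@H]1[C@@H](OC(=O)CC(C)C)[C@@H](O)C(C)(C)[C@@H]2[C@H]3C(=O)C=C(C)[C@@H]2[C@@]13C | target

Total step count: 18. Longest linear sequence: 18 steps (from 1).

Steps most likely to fail

Step 11. Closure of the strained four-membered ring may be slower than intermolecular coupling of the α-keto radical, than hydrogen abstraction that returns the dione, or than transannular aldol addition if enolisation at hindered C11 is incomplete.
The fallback sets out from 16 and comes back at 18. 16 is deprotonated as before to 17, and both enolates are trapped with Me3SiCl to give the bis(trimethylsilyl enol ether) F1, a neutral compound that can be freed from amine and salts. F1 is then oxidised at high dilution with (NH4)2Ce(NO3)6 (tetravalent cerium) and NaHCO3 in MeCN at −20 °C. The radical cation of the tetrasubstituted enol silane is captured by the second enol silane, and loss of both silyl groups gives 18. This is the known oxidative coupling of silyl bis-enol ethers. No basic enolate is present, so the aldol and proton-transfer channels are closed.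

Step 13. Facial discrimination at C1 may be poor, because the catalyst has to tell quaternary C11 from the vinyl carbon on a nearly mirror-symmetric cage. Reduction next to C11 may also be slow.
The fallback sets out from 19 and comes back at 21, giving up reagent control for separation and recycling. iBu2AlH in toluene at −78 °C reduces the C1 ketone to the masked (R)-alcohol F2 and its masked C1 epimer F3. Methanolysis with K2CO3 (cat.) in MeOH unmasks both and gives 21 and the C1-epimeric allylic alcohol F4. These are diastereomers and are separated by chromatography. F4 is oxidised with MnO2 back to 18 and sent through steps 12 and 13 again.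

Step 6. The sigmatropic shift may be slowed by crowding between the methyl-bearing migrating carbon and the tert-alkyl group on the same face. Decomposition or hydrolysis of the ketene acetal could then take over.
The fallback sets out from 6 and comes back at 11, and brings in the C11 methyl group only after the C10-C11 bond exists. Mitsunobu reaction of 6 with acetic acid (PPh3, DIAD) gives the cis-acetate F5. LiN(iPr)2 and Me3SiCl give the unsubstituted silyl ketene acetal F6, whose CH2 terminus is the smallest possible migrating carbon. Its rearrangement gives the trimethylsilyl ester F7, and work-up gives the acetic acid derivative F8. Double deprotonation of F8 with LiN(iPr)2 (2.2 equiv) gives the dilithium dianion F9, which is methylated at C11 with MeI to give 11. The C11 configuration is again of no consequence.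

Further compounds
F1 | step 11 | bis(trimethylsilyl enol ether) of 16 | C[Si](C)(C)OC1=C(C)[C@H]2C(C)=CC(O[Si](C)(C)C)=C[C@H]2C(C)(C)C=C1
F2 | step 13 | masked (R)-alcohol (C1-OH, C7 triethylsilyl dienol ether) | O[C@@H]1C=CC(C)(C)[C@@H]2[C@H]3C(O[Si](CC)(CC)CC)=CC(=C)[C@@H]2[C@@]13C
F3 | step 13 | masked C1 epimer of F2 | O[C@H]1C=CC(C)(C)[C@@H]2[C@H]3C(O[Si](CC)(CC)CC)=CC(=C)[C@@H]2[C@@]13C
F4 | step 13 | C1-epimeric allylic alcohol (epimer of 21) | O[C@H]1C=CC(C)(C)[C@@H]2[C@H]3C(=O)C=C(C)[C@@H]2[C@@]13C
F5 | step 6 | (1S,4R)-2-methyl-4-(2-methylbut-3-en-2-yl)cyclohex-2-en-1-yl acetate (cis) | CC(=O)O[C@H]1CC[C@@H](C(C)(C)C=C)C=C1C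
F6 | step 6 | trimethylsilyl ketene acetal of F5 | C=C(O[Si](C)(C)C)O[C@H]1CC[C@@H](C(C)(C)C=C)C=C1C
F7 | step 6 | trimethylsilyl ester of F8 | C[Si](C)(C)OC(=O)C[C@H]1C(C)=CCC[C@H]1C(C)(C)C=C
F8 | step 6 | 2-[(1R,6R)-2-methyl-6-(2-methylbut-3-en-2-yl)cyclohex-2-en-1-yl]acetic acid | OC(=O)C[C@H]1C(C)=CCC[C@H]1C(C)(C)C=C
F9 | step 6 | dilithium dianion of F8 | [Li]OC(O[Li])=C[C@H]1C(C)=CCC[C@H]1C(C)(C)C=C
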